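The earlier runs and the new flask stem from a simulated flask on assumed constants.

Per hour is the unit to think in: one constant in that unit carries this reckoning, so first find which concentration sets the order of the rate.

| flask | substrate | coupling partner | capture agent | remark | time |
|---|---|---|---|---|---|
| epsilon | 23 mM | 1.2 equiv | 2.3 mM | run made earlier |  |
| theta | 32 mM | 1.2 equiv | 2.3 mM | run made earlier |  |
| gamma | 51 mM | 1.2 equiv | 2.3 mM | run made earlier |  |
| eta | 23 mM | 1.2 equiv | 4.6 mM | run made earlier |  |
| Wednesday's | 23 mM (fed, over 2.0 h) | 1.20 equiv | 2.30 mM | all else is in the flask from the start; the feed brings no volume worth counting | 3.0 h |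
| Monday's | 23 mM | 1.20 equiv | 2.30 mM | everything together at the start | 3.0 h |
| Friday's | 23 mM | 1.20 equiv (fed, over 2.0 h) | 2.30 mM | all else is in the flask from the start; the feed brings no volume worth counting | 3.0 h |

epsilon run (percent of the substrate charged): time / h: target / % = 0.250: 23; 0.417: 29; 0.667: 46; 1.00: 59; 2.00: 74; 3.00: 80

theta run (percent of the substrate charged): time / min: target / % = 20.0: 29; 40.0: 48; 50.0: 51; 80.0: 69; 90.0: 70; 120: 74

gamma run (percent of the substrate charged): time / min: target / % = 8.00: 12; 20.0: 27; 40.0: 48; 60.0: 59; 80.0: 67; 120: 78

eta run (percent of the substrate charged): time / min: target / % = 20.0: 29; 40.0: 45; 60.0: 60; 80.0: 66; 120: 67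

(scatter of a reading: 2 percentage points)

- what was read earlier has a scatter of 2 percentage points, one standard deviation
- reactions considered so far: substrate <-> tight pair; tight pair <-> loose pair; coupling partner + tight pair -> target; coupling partner + loose pair -> isomer of the product; substrate -> decomposition product; capture agent + tight pair -> trapped intermediate

- the flask that comes out highest in amount of target, in percent of the substrate charged, or "all alike" when all lie within 1.5 percentage points (Wednesday's / Monday's / Friday's / all alike)
- target at the end, in percent of the substrate charged, Wednesday's
- target at the end, in percent of the substrate charged, Monday's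
- target at the end, in percent of the substrate charged, Friday's

Look at theta and gamma: at 40.0 min they read 48% and 48%, though the gamma charge is 1.59 times the theta charge. So with partner charged in step with substrate the percent does not follow the charge, which says that the orders in c_substrate and c_coupling partner sum to one. No earlier run moves partner away from 1.2 equiv, so I take first order in c_substrate and zero order in c_coupling partner as a working choice, not as a finding. A first-order curve also needs no plateau, because the reading at twice a time, over the reading at that time, is one plus the exponential decay over that time. Pooling both runs at 40.0 min and 80.0 min gives the substrate clock k, the first-order constant of the rate-limiting step, 1.31 h⁻¹, as a reading.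

My reckoning: Monday's keeps 1.95% of its substrate at 3.0 h and repeats epsilon, about 80%. Wednesday's holds 35.3% when its feed ends and 9.50% at 3.0 h. With Monday's split, that gives about 73.8% of target. I give Friday's no number: its partner enters over 2.0 h, longer than the clock time 0.763 h, so c_coupling partner may enter the order.

The forecast names Monday's, with 80% there, 74% for Wednesday's and 60% for Friday's (range 45% to 72%), on the ground that “partner stays scarce, so the agent is consumed early”.

The flasks give Monday's highest: Monday's 79.7%, Wednesday's 72.8%, Friday's 75.8%.

    substrate ⇌ tight pair (K = 0.00300, k = 3.65 × 10⁻⁴ s⁻¹)
    tight pair ⇌ loose pair (K = 0.338, k = 2.71 s⁻¹)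
    coupling partner + tight pair → target (k = 74.9 M⁻¹ s⁻¹)
    coupling partner + loose pair → isomer of the product (k = 49.6 M⁻¹ s⁻¹)
    substrate → decomposition product (k = 3.24 × 10⁻⁶ s⁻¹)
    capture agent + tight pair → trapped intermediate (k = 0.384 M⁻¹ s⁻¹)

Wednesday's substrate stood at 37.1% at 2.00 h, against the clock's 35.3%, and at 11.6% at 3.00 h, against 9.50%, while its target climbed from 51.9% to 72.8% after the feed stopped. Friday's target stood at 66.0% at 2.00 h and reached 75.8% at 3.00 h, above the forecast's range, with 95.5% of the capture agent's own charge still free.

Take a neighbour: Monday's flask, but with 4.80 equiv of partner. The clock has no partner in it, so it again says 1.95% of substrate left; the computed flask holds 1.99%, with 85.3% of target.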